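**Retrosynthetic overview**
- The ester between the two halves is cut first: the carboxylate of the cyclohexene acid opens a spiro-epoxide on the lactone half, giving the primary ester and the tertiary alcohol together.
- Each six-membered carbocycle is formed first in its half, by one isothiourea-catalysed cascade on an acyclic enoic acid: nitronate Michael addition to the unsaturated acylammonium ion, then aldol-β-lactonisation onto a tethered α-silyloxy ketone.
- Lactone half: the seven-membered lactone is formed second, by translactonisation of the β-lactone with the side-chain alcohol. Cyclohexene half: the same kind of β-lactone loses CO2 to give the ring alkene.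
- The enoic acids come from 3-methylbutanal and a 1-silyloxybut-3-en-2-one by enamine-catalysed Michael addition (first stereocentre) and Horner–Wadsworth–Emmons olefination.

Assumption: the SMILES is taken as drawn, so the isopropyl-bearing carbon is trans to the side chain in the lactone half and cis to it in the cyclohexene half; the two halves are therefore built in opposite enantiomeric series at that carbon.

**Route**

Step 1
Reactants: 1 (tert-butyldimethylsilyloxy)acetaldehyde; 2 vinylmagnesium bromide (CH2=CHMgBr)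
Product: 3 1-[(tert-butyldimethylsilyl)oxy]but-3-en-2-ol (racemic)
Conditions: THF, −78 → 0 °C; then H2O
Reagents that add atoms: none
Why: Grignard 1,2-addition to an aldehyde; the racemic carbinol centre is erased in step 2.

Step 2
Reactants: 3 1-[(tert-butyldimethylsilyl)oxy]but-3-en-2-ol
Product: 4 1-[(tert-butyldimethylsilyl)oxy]but-3-en-2-one
Conditions: Dess–Martin periodinane, CH2Cl2, 0 °C → rt; used directly
Reagents that add atoms: none
Why: Dess–Martin oxidation of a secondary allylic alcohol gives the vinyl ketone under neutral conditions that do not polymerise it.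

Step 3
Reactants: 5 3-nitropropanoic acid; 6 2-(trimethylsilyl)ethanol
Product: 7 2-(trimethylsilyl)ethyl 3-nitropropanoate
Conditions: EDC·HCl, DMAP (5 mol %), CH2Cl2, 0 °C → rt
Reagents that add atoms: none
Why: carbodiimide (Steglich-type) esterification; the fluoride-labile ester later unmasks both acrylic acids.

Step 4
Reactants: 7 2-(trimethylsilyl)ethyl 3-nitropropanoate; 8 (triisopropylsiloxy)methyl chloride
Product: 9 2-(trimethylsilyl)ethyl 3-nitro-2-{[(triisopropylsilyl)oxy]methyl}propanoate (racemic)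
Conditions: LiN(iPr)2 (2.1 equiv), THF/DMPU, −78 °C; then 8, −78 → −40 °C; AcOH, −78 °C
Reagents that add atoms: none
Why: double deprotonation gives the nitronate/ester-enolate dianion, which is C-alkylated at the more nucleophilic ester α-carbon by the α-chloro ether (dianion alkylation of a β-nitro ester); the racemic centre becomes sp2 later.

Step 5
Reactants: 10 3-methylbutanal; 4 1-[(tert-butyldimethylsilyl)oxy]but-3-en-2-one; 11 diethylphosphonoacetic acid
Product: 13 (2E,4S)-8-[(tert-butyldimethylsilyl)oxy]-7-oxo-4-(propan-2-yl)oct-2-enoic acid, via keto aldehyde 12 (not isolated)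
Conditions: (S)-2-[methoxy(diphenyl)methyl]pyrrolidine (5 mol %), ethyl 3,4-dihydroxybenzoate (20 mol %), neat, 4 °C; excess 10 removed in vacuo; then 11, Zn(OTf)2, TMEDA, DBU, THF, rt
Reagents that add atoms: none
Why: enamine-catalysed asymmetric Michael addition of the aldehyde to the vinyl ketone, in which the enone attacks the enamine face away from the diphenyl(methoxy)methyl group and sets the (S) centre, followed in the same flask by an E-selective Horner–Wadsworth–Emmons reaction of the aldehyde that gives the free enoic acid directly.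

Step 6
Reactants: 13 (2E,4S)-8-[(tert-butyldimethylsilyl)oxy]-7-oxo-4-(propan-2-yl)oct-2-enoic acid; 9 2-(trimethylsilyl)ethyl 3-nitro-2-{[(triisopropylsilyl)oxy]methyl}propanoate
Product: 15 2-(trimethylsilyl)ethyl (2E)-3-[(1S,2R,3S,6R)-6-{[(tert-butyldimethylsilyl)oxy]methyl}-8-oxo-3-(propan-2-yl)-7-oxabicyclo[4.2.0]octan-2-yl]-2-{[(triisopropylsilyl)oxy]methyl}prop-2-enoate, via nitro β-lactone 14 (not isolated)
Conditions: 13, TsCl, iPr2NEt, LiCl, (2S,3R)-HyperBTM [(2S,3R)-3-isopropyl-2-phenyl-3,4-dihydro-2H-benzo[4,5]thiazolo[3,2-a]pyrimidine] (20 mol %), CH2Cl2, 0 °C; lithium nitronate of 9 (from 9, LiN(SiMe3)2, THF, −78 °C), −40 °C → rt; then DBU, 0 °C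
Reagents that add atoms: none
Why: Proposed new method: the acid is activated as its tosyl mixed anhydride and captured by the isothiourea as an s-cis α,β-unsaturated acylammonium ion (carbonyl O held syn to S), the nitronate of 9 adds to the β-carbon on the face away from the catalyst phenyl group (sets C2), iPr2NEt then converts the saturated acylammonium ion into the ammonium enolate, which attacks the tethered α-silyloxy ketone from the same open face (sets C1, cis to the new side chain) and lactonises through the aldolate oxygen (fixes C6 by the cis ring fusion and releases the catalyst), and DBU finally eliminates HNO2 from the β-nitro ester (E1cB) to the more stable E-acrylate; the closest known reaction types are the nucleophile-catalysed Michael–aldol–β-lactonisation of unsaturated acylammonium ions with ketone-bearing malonates, the isothiourea-catalysed addition of nitronates to unsaturated acylammonium ions and the nucleophile-catalysed aldol-lactonisation (NCAL) of keto acids, but an external nitronate combined with a ketone tethered to the acyl unit, and a β-nitro ester used as an acrylate β-anion equivalent in this manifold, have not been shown.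

Step 7
Reactants: 15 unsaturated bicyclic β-lactone
Product: 17 2-(trimethylsilyl)ethyl (5aR,6S,9R,9aS)-9-hydroxy-9-(hydroxymethyl)-1-oxo-6-(propan-2-yl)-1,3,5a,6,7,8,9,9a-octahydro-2-benzoxepine-4-carboxylate, via diol β-lactone 16 (not isolated)
Conditions: HF·pyridine, pyridine/THF, 0 °C → rt; then Et3N, rt
Reagents that add atoms: none
Why: acidic fluoride removes both silyl ethers but not the silylethyl ester, and the freed allylic alcohol, cis to the acyl group, opens the strained β-lactone at the carbonyl (translactonisation) to the seven-membered lactone and the tertiary alcohol with all four centres unchanged, whereas the other primary alcohol cannot reach that carbonyl without a bicyclo[2.1.1] intermediate.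

Step 8
Reactants: 17 diol lactone
Product: 18 2-(trimethylsilyl)ethyl (5aR,6S,9R,9aS)-1-oxo-6-(propan-2-yl)-1,5a,6,7,8,9a-hexahydro-3H-spiro[2-benzoxepine-9,2'-oxirane]-4-carboxylate
Conditions: PPh3, DIAD, toluene, 0 → 60 °C
Reagents that add atoms: none
Why: Mitsunobu cyclodehydration of a primary/tertiary 1,2-diol activates only the primary hydroxyl, which the tertiary oxygen displaces, so C9 keeps its configuration.

Step 9
Reactants: 10 3-methylbutanal; 4 1-[(tert-butyldimethylsilyl)oxy]but-3-en-2-one; 11 diethylphosphonoacetic acid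
Product: 20 (2E,4R)-8-[(tert-butyldimethylsilyl)oxy]-7-oxo-4-(propan-2-yl)oct-2-enoic acid, via keto aldehyde 19 (not isolated)
Conditions: (R)-2-[methoxy(diphenyl)methyl]pyrrolidine (5 mol %), ethyl 3,4-dihydroxybenzoate (20 mol %), neat, 4 °C; excess 10 removed in vacuo; then 11, Zn(OTf)2, TMEDA, DBU, THF, rt
Reagents that add atoms: none
Why: the same enamine-catalysed Michael addition and Horner–Wadsworth–Emmons sequence as step 5, with the enantiomeric catalyst setting the (R) centre.

Step 10
Reactants: 20 (2E,4R)-8-[(tert-butyldimethylsilyl)oxy]-7-oxo-4-(propan-2-yl)oct-2-enoic acid; 9 2-(trimethylsilyl)ethyl 3-nitro-2-{[(triisopropylsilyl)oxy]methyl}propanoate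
Product: 22 2-(trimethylsilyl)ethyl (2E)-3-[(1S,2R,3R,6R)-6-{[(tert-butyldimethylsilyl)oxy]methyl}-8-oxo-3-(propan-2-yl)-7-oxabicyclo[4.2.0]octan-2-yl]-2-{[(triisopropylsilyl)oxy]methyl}prop-2-enoate, via nitro β-lactone 21 (not isolated)
Conditions: 20, TsCl, iPr2NEt, LiCl, (2S,3R)-HyperBTM (20 mol %), CH2Cl2, 0 °C; lithium nitronate of 9 (from 9, LiN(SiMe3)2, THF, −78 °C), −40 °C → rt; then DBU, 0 °C
Reagents that add atoms: none
Why: Proposed new method: the same acylammonium Michael / aldol-β-lactonisation cascade and HNO2 elimination as in step 6, here on the (4R) acid, where the catalyst again fixes C2 in the same spatial sense so the side chain is cis to the isopropyl group (the two β-lactone centres are lost in step 11, and the robust triisopropylsilyl ether keeps the side-chain alcohol from opening the β-lactone); the closest known reaction types are the nucleophile-catalysed Michael–aldol–β-lactonisation, the isothiourea-catalysed nitronate addition to unsaturated acylammonium ions and the NCAL of keto acids.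

Step 11
Reactants: 22 unsaturated bicyclic β-lactone (cis series)
Product: 23 2-(trimethylsilyl)ethyl (2E)-3-[(1S,6R)-3-{[(tert-butyldimethylsilyl)oxy]methyl}-6-(propan-2-yl)cyclohex-2-en-1-yl]-2-{[(triisopropylsilyl)oxy]methyl}prop-2-enoate
Conditions: o-xylene, 140 °C, sealed tube
Reagents that add atoms: none
Why: thermal stereospecific [2+2] cycloreversion of the β-lactone expels CO2 and places the ring alkene regiospecifically between the two former lactone carbons, leaving the two remaining centres untouched.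

Step 12
Reactants: 23 silyl-protected cyclohexene ester
Product: 24 (2E)-2-(hydroxymethyl)-3-[(1S,6R)-3-(hydroxymethyl)-6-(propan-2-yl)cyclohex-2-en-1-yl]prop-2-enoic acid
Conditions: Bu4NF (4 equiv), THF, 0 °C → rt; aq. KHSO4 work-up
Reagents that add atoms: none
Why: fluoride cleaves both silyl ethers and fragments the 2-(trimethylsilyl)ethyl ester (loss of ethene) in one operation.

Step 13
Reactants: 24 cyclohexene diol acid; 18 spiro-epoxide
Product: 25 2-(trimethylsilyl)ethyl (5aR,6S,9R,9aS)-9-hydroxy-9-{[(2E)-2-(hydroxymethyl)-3-[(1S,6R)-3-(hydroxymethyl)-6-(propan-2-yl)cyclohex-2-en-1-yl]prop-2-enoyl]oxymethyl}-1-oxo-6-(propan-2-yl)-1,3,5a,6,7,8,9,9a-octahydro-2-benzoxepine-4-carboxylate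
Conditions: 24 (1.3 equiv), Cs2CO3 (0.3 equiv), DMF, 60 °C
Reagents that add atoms: none
Why: SN2 opening of the 2,2-disubstituted epoxide by the caesium carboxylate at the unhindered methylene carbon gives the primary ester and the tertiary alcohol with C9 untouched, the carboxylate being far more nucleophilic than the free allylic alcohols.

Step 14
Reactants: 25 coupled silylethyl ester
Product: 26 target acid CNP0361406.7
Conditions: TASF [tris(dimethylamino)sulfonium difluorotrimethylsilicate], DMF, 0 °C → rt; aq. KHSO4 work-up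
Reagents that add atoms: none
Why: anhydrous fluoride attacks silicon and fragments the 2-(trimethylsilyl)ethyl ester to the carboxylate under conditions mild enough for the two other esters and the β-hydroxy lactone.

**Compound list**

1 | (tert-butyldimethylsilyloxy)acetaldehyde | O=CCO[Si](C)(C)C(C)(C)C | starting material
2 | vinylmagnesium bromide | C=C[Mg]Br | starting material
3 | 1-[(tert-butyldimethylsilyl)oxy]but-3-en-2-ol (racemic) | C=CC(O)CO[Si](C)(C)C(C)(C)C | intermediate
4 | 1-[(tert-butyldimethylsilyl)oxy]but-3-en-2-one | C=CC(=O)CO[Si](C)(C)C(C)(C)C | intermediate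
5 | 3-nitropropanoic acid | OC(=O)CC[N+](=O)[O-] | starting material
6 | 2-(trimethylsilyl)ethanol | OCC[Si](C)(C)C | starting material
7 | 2-(trimethylsilyl)ethyl 3-nitropropanoate | [O-][N+](=O)CCC(=O)OCC[Si](C)(C)C | intermediate
8 | (triisopropylsiloxy)methyl chloride | ClCO[Si](C(C)C)(C(C)C)C(C)C | starting material
9 | 2-(trimethylsilyl)ethyl 3-nitro-2-{[(triisopropylsilyl)oxy]methyl}propanoate (racemic) | [O-][N+](=O)CC(CO[Si](C(C)C)(C(C)C)C(C)C)C(=O)OCC[Si](C)(C)C | intermediate
10 | 3-methylbutanal | CC(C)CC=O | starting material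
11 | diethylphosphonoacetic acid | CCOP(=O)(CC(=O)O)OCC | starting material
12 | (2S)-6-[(tert-butyldimethylsilyl)oxy]-5-oxo-2-(propan-2-yl)hexanal | O=C[C@H](C(C)C)CCC(=O)CO[Si](C)(C)C(C)(C)C | intermediate
13 | (2E,4S)-8-[(tert-butyldimethylsilyl)oxy]-7-oxo-4-(propan-2-yl)oct-2-enoic acid | OC(=O)/C=C/[C@H](C(C)C)CCC(=O)CO[Si](C)(C)C(C)(C)C | intermediate
14 | nitro β-lactone: as 15, but the side chain is the saturated 1-nitro-2-(silyloxymethyl)-2-(ester)ethyl group (mixture at its two carbons); ring centres as in 15 | CC(C)(C)[Si](C)(C)OC[C@@]12CC[C@@H](C(C)C)[C@H](C([N+](=O)[O-])C(CO[Si](C(C)C)(C(C)C)C(C)C)C(=O)OCC[Si](C)(C)C)[C@@H]1C(=O)O2 | intermediate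
15 | 2-(trimethylsilyl)ethyl (2E)-3-[(1S,2R,3S,6R)-6-{[(tert-butyldimethylsilyl)oxy]methyl}-8-oxo-3-(propan-2-yl)-7-oxabicyclo[4.2.0]octan-2-yl]-2-{[(triisopropylsilyl)oxy]methyl}prop-2-enoate | CC(C)(C)[Si](C)(C)OC[C@@]12CC[C@@H](C(C)C)[C@H](/C=C(\CO[Si](C(C)C)(C(C)C)C(C)C)C(=O)OCC[Si](C)(C)C)[C@@H]1C(=O)O2 | intermediate
16 | diol β-lactone: 15 with both silyl ethers replaced by OH | OC[C@@]12CC[C@@H](C(C)C)[C@H](/C=C(\CO)C(=O)OCC[Si](C)(C)C)[C@@H]1C(=O)O2 | intermediate
17 | 2-(trimethylsilyl)ethyl (5aR,6S,9R,9aS)-9-hydroxy-9-(hydroxymethyl)-1-oxo-6-(propan-2-yl)-1,3,5a,6,7,8,9,9a-octahydro-2-benzoxepine-4-carboxylate | OC[C@@]1(O)CC[C@@H](C(C)C)[C@@H]2C=C(C(=O)OCC[Si](C)(C)C)COC(=O)[C@@H]21 | intermediate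
18 | 2-(trimethylsilyl)ethyl (5aR,6S,9R,9aS)-1-oxo-6-(propan-2-yl)-1,5a,6,7,8,9a-hexahydro-3H-spiro[2-benzoxepine-9,2'-oxirane]-4-carboxylate | C1O[C@@]12CC[C@@H](C(C)C)[C@@H]3C=C(C(=O)OCC[Si](C)(C)C)COC(=O)[C@@H]32 | intermediate
19 | (2R)-6-[(tert-butyldimethylsilyl)oxy]-5-oxo-2-(propan-2-yl)hexanal | O=C[C@@H](C(C)C)CCC(=O)CO[Si](C)(C)C(C)(C)C | intermediate
20 | (2E,4R)-8-[(tert-butyldimethylsilyl)oxy]-7-oxo-4-(propan-2-yl)oct-2-enoic acid | OC(=O)/C=C/[C@@H](C(C)C)CCC(=O)CO[Si](C)(C)C(C)(C)C | intermediate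
21 | nitro β-lactone of the cis series: as 22, but the side chain is the saturated nitro ester (mixture at its two carbons) | CC(C)(C)[Si](C)(C)OC[C@@]12CC[C@H](C(C)C)[C@H](C([N+](=O)[O-])C(CO[Si](C(C)C)(C(C)C)C(C)C)C(=O)OCC[Si](C)(C)C)[C@@H]1C(=O)O2 | intermediate
22 | 2-(trimethylsilyl)ethyl (2E)-3-[(1S,2R,3R,6R)-6-{[(tert-butyldimethylsilyl)oxy]methyl}-8-oxo-3-(propan-2-yl)-7-oxabicyclo[4.2.0]octan-2-yl]-2-{[(triisopropylsilyl)oxy]methyl}prop-2-enoate | CC(C)(C)[Si](C)(C)OC[C@@]12CC[C@H](C(C)C)[C@H](/C=C(\CO[Si](C(C)C)(C(C)C)C(C)C)C(=O)OCC[Si](C)(C)C)[C@@H]1C(=O)O2 | intermediate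
23 | 2-(trimethylsilyl)ethyl (2E)-3-[(1S,6R)-3-{[(tert-butyldimethylsilyl)oxy]methyl}-6-(propan-2-yl)cyclohex-2-en-1-yl]-2-{[(triisopropylsilyl)oxy]methyl}prop-2-enoate | CC(C)[C@H]1CCC(CO[Si](C)(C)C(C)(C)C)=C[C@H]1/C=C(\CO[Si](C(C)C)(C(C)C)C(C)C)C(=O)OCC[Si](C)(C)C | intermediate
24 | (2E)-2-(hydroxymethyl)-3-[(1S,6R)-3-(hydroxymethyl)-6-(propan-2-yl)cyclohex-2-en-1-yl]prop-2-enoic acid | CC(C)[C@H]1CCC(CO)=C[C@H]1/C=C(\CO)C(=O)O | intermediate
25 | 2-(trimethylsilyl)ethyl ester of the target (name as in step 13) | CC(C)[C@H]1CCC(CO)=C[C@H]1/C=C(\CO)C(=O)OC[C@@]1(O)CC[C@@H](C(C)C)[C@@H]2C=C(C(=O)OCC[Si](C)(C)C)COC(=O)[C@@H]21 | intermediate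
26 | (5aR,6S,9R,9aS)-9-hydroxy-9-{[(2E)-2-(hydroxymethyl)-3-[(1S,6R)-3-(hydroxymethyl)-6-(propan-2-yl)cyclohex-2-en-1-yl]prop-2-enoyl]oxymethyl}-1-oxo-6-(propan-2-yl)-1,3,5a,6,7,8,9,9a-octahydro-2-benzoxepine-4-carboxylic acid (CNP0361406.7) | CC(C)[C@H]1CCC(CO)=C[C@H]1/C=C(\CO)C(=O)OC[C@@]1(O)CC[C@@H](C(C)C)[C@@H]2C=C(C(=O)O)COC(=O)[C@@H]21 | target

**Step count and risks**

Total step count: 14. Longest linear sequence: 8 steps (steps 1, 2, 5, 6, 7, 8, 13, 14; the cyclohexene half is equally long through steps 1, 2, 9, 10, 11, 12, 13, 14).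

The three steps most likely to fail:

Step 6 (proposed new cascade, lactone half). The risks are a sluggish nitronate addition to a β-alkyl, γ-branched acylammonium ion and O-acylation of the nitronate. The fallback uses only known reaction types, sets out from 12 and comes back at 15. Aldehyde 12 is isolated and homologated with (triphenylphosphoranylidene)acetaldehyde in toluene to (2E,4S)-8-[(tert-butyldimethylsilyl)oxy]-7-oxo-4-(propan-2-yl)oct-2-enal F1. Iminium-catalysed Michael addition of nitro ester 9 with (R)-α,α-diphenylprolinol trimethylsilyl ether and benzoic acid gives the nitro aldehyde F2, with the new centre configured as C2 of 15. DBU then eliminates HNO2 to the (E)-acrylate aldehyde F3. Pinnick oxidation (NaClO2, NaH2PO4, 2-methylbut-2-ene, tBuOH/H2O) gives the keto acid F4. The known aldol-lactonisation of keto acids (TsCl, iPr2NEt, LiCl, (2S,3R)-HyperBTM) closes F4 to 15.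

Step 10 (the same new cascade on the cis series). The substrate centre and the catalyst may be mismatched, and the aldol must pass through a chair with one axial substituent. The fallback sets out from 19 and comes back at 22. Aldehyde 19 is isolated and converted with (triphenylphosphoranylidene)acetaldehyde into (2E,4R)-8-[(tert-butyldimethylsilyl)oxy]-7-oxo-4-(propan-2-yl)oct-2-enal F5. Iminium-catalysed Michael addition of 9 with (R)-α,α-diphenylprolinol trimethylsilyl ether gives the nitro aldehyde F6, and DBU gives the (E)-acrylate aldehyde F7. Pinnick oxidation gives the keto acid F8, which the aldol-lactonisation (TsCl, iPr2NEt, LiCl, (2S,3R)-HyperBTM) closes to 22. The configuration of the two β-lactone carbons does not matter here, because step 11 removes them.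

Step 13 (fragment union by epoxide opening). The risks are slow attack of a hindered, conjugated carboxylate next to a quaternary carbon and carboxylate exchange at the allylic lactone C–O bond. The fallback replaces epoxide opening by esterification of a diol; it sets out from 24 and 17 and comes back at 26, so steps 8 and 14 are not needed. Acid 24 is persilylated (TBSCl, imidazole, DMF) to the bis(silyl ether) silyl ester F9. K2CO3 in MeOH/THF/H2O cleaves only the silyl ester and gives the bis(tert-butyldimethylsilyl)-protected acid F10. F10 is coupled with the primary hydroxyl of diol 17 (EDC·HCl, DMAP, CH2Cl2; the tertiary hydroxyl does not react) to give the protected ester F11. TASF in DMF then removes both silyl ethers and the silylethyl ester in one operation to give 26.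

**Further compounds**

F1 | step 6 | (2E,4S)-8-[(tert-butyldimethylsilyl)oxy]-7-oxo-4-(propan-2-yl)oct-2-enal | O=C/C=C/[C@H](C(C)C)CCC(=O)CO[Si](C)(C)C(C)(C)C
F2 | step 6 | nitro aldehyde (Michael adduct of 9 and F1; mixture at the nitro and ester carbons; other centres as in 15) | O=CC[C@@H](C([N+](=O)[O-])C(CO[Si](C(C)C)(C(C)C)C(C)C)C(=O)OCC[Si](C)(C)C)[C@H](C(C)C)CCC(=O)CO[Si](C)(C)C(C)(C)C
F3 | step 6 | (E)-acrylate aldehyde (F2 after loss of HNO2) | O=CC[C@@H](/C=C(\CO[Si](C(C)C)(C(C)C)C(C)C)C(=O)OCC[Si](C)(C)C)[C@H](C(C)C)CCC(=O)CO[Si](C)(C)C(C)(C)C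
F4 | step 6 | keto acid (F3 with CHO oxidised to COOH) | OC(=O)C[C@@H](/C=C(\CO[Si](C(C)C)(C(C)C)C(C)C)C(=O)OCC[Si](C)(C)C)[C@H](C(C)C)CCC(=O)CO[Si](C)(C)C(C)(C)C
F5 | step 10 | (2E,4R)-8-[(tert-butyldimethylsilyl)oxy]-7-oxo-4-(propan-2-yl)oct-2-enal | O=C/C=C/[C@@H](C(C)C)CCC(=O)CO[Si](C)(C)C(C)(C)C
F6 | step 10 | nitro aldehyde of the cis series (Michael adduct of 9 and F5; mixture at the nitro and ester carbons) | O=CC[C@@H](C([N+](=O)[O-])C(CO[Si](C(C)C)(C(C)C)C(C)C)C(=O)OCC[Si](C)(C)C)[C@@H](C(C)C)CCC(=O)CO[Si](C)(C)C(C)(C)C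
F7 | step 10 | (E)-acrylate aldehyde of the cis series | O=CC[C@@H](/C=C(\CO[Si](C(C)C)(C(C)C)C(C)C)C(=O)OCC[Si](C)(C)C)[C@@H](C(C)C)CCC(=O)CO[Si](C)(C)C(C)(C)C
F8 | step 10 | keto acid of the cis series | OC(=O)C[C@@H](/C=C(\CO[Si](C(C)C)(C(C)C)C(C)C)C(=O)OCC[Si](C)(C)C)[C@@H](C(C)C)CCC(=O)CO[Si](C)(C)C(C)(C)C
F9 | step 13 | tert-butyldimethylsilyl ester of 24 with both hydroxyls as tert-butyldimethylsilyl ethers | CC(C)[C@H]1CCC(CO[Si](C)(C)C(C)(C)C)=C[C@H]1/C=C(\CO[Si](C)(C)C(C)(C)C)C(=O)O[Si](C)(C)C(C)(C)C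
F10 | step 13 | acid 24 with both hydroxyls as tert-butyldimethylsilyl ethers | CC(C)[C@H]1CCC(CO[Si](C)(C)C(C)(C)C)=C[C@H]1/C=C(\CO[Si](C)(C)C(C)(C)C)C(=O)O
F11 | step 13 | ester of F10 and the primary hydroxyl of 17 (bis-silyl ether of 25) | CC(C)[C@H]1CCC(CO[Si](C)(C)C(C)(C)C)=C[C@H]1/C=C(\CO[Si](C)(C)C(C)(C)C)C(=O)OC[C@@]1(O)CC[C@@H](C(C)C)[C@@H]2C=C(C(=O)OCC[Si](C)(C)C)COC(=O)[C@@H]21
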